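The two C2'=C3' double bonds of the identical 3-methylbut-2-enyl chains on C3 and C5 of ring A (the hexasubstituted 2,6-dihydroxy-4-methoxyphenyl ring) are the disconnection. Each alkene ends in a gem-dimethyl carbon and so has no geometry. One two-directional ruthenium-catalysed cross-metathesis with 2-methylbut-2-ene can therefore form both at the very end, after all Lewis-acid chemistry. The substrate for that step is the 3,5-diallyl triphenol ketone. It is built from 1,3,5-trimethoxybenzene and pivalate-protected 3-hydroxybenzoic acid by Friedel–Crafts aroylation, removal of both ortho methyl ethers, O-allylation, double Claisen rearrangement and ester cleavage.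

Key step: step 7

Assumption: the target has no stereocentre and no stereogenic double bond (each new alkene carbon bears two methyl groups), so it is achiral and the route needs no stereocontrol.

Step 1
Reactants: 1 3-hydroxybenzoic acid
Product: 2 3-(pivaloyloxy)benzoic acid
Conditions: PivCl (1.1 equiv), NaOH (2.2 equiv), H2O/THF, 0 °C → rt; then 2 M HCl to pH 2
Reagents that add atoms: pivaloyl chloride, CC(C)(C)C(=O)Cl
Why: Schotten–Baumann O-acylation, in which the phenoxide is far more nucleophilic than the carboxylate and any mixed anhydride is hydrolysed on work-up; the hindered pivalate is chosen because it should survive the Lewis acids, the carbonate base and the 195 °C of the later steps.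

Step 2
Reactants: 2 3-(pivaloyloxy)benzoic acid; 3 1,3,5-trimethoxybenzene
Product: 5 3-(2,4,6-trimethoxybenzoyl)phenyl pivalate, via acid chloride 4 (not isolated)
Conditions: (COCl)2, DMF (cat.), CH2Cl2, 0 °C → rt, evaporate; then 3, AlCl3 (1.5 equiv), CH2Cl2, 0 °C; ice/1 M HCl
Reagents that add atoms: oxalyl chloride, O=C(Cl)C(=O)Cl (supplies the chlorine of intermediate 4; no reagent atom remains in 5)
Why: Friedel–Crafts acylation of a strongly activated arene whose three ring positions are equivalent and whose ketone product is deactivated towards a second acylation, while any ortho-demethylated by-product converges to 7 in step 3.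

Step 3
Reactants: 5 3-(2,4,6-trimethoxybenzoyl)phenyl pivalate
Product: 7 3-(2,6-dihydroxy-4-methoxybenzoyl)phenyl pivalate, via mono-demethylated ketone 6 (not isolated)
Conditions: BCl3 (1 M in CH2Cl2, 4 equiv), CH2Cl2, −10 °C → rt; ice/1 M HCl
Reagents that add atoms: none
Why: Chelation-directed Lewis-acid ether cleavage, in which boron held between the ketone oxygen and an ortho methoxy oxygen makes that methyl group electrophilic towards chloride, so both ortho methyl groups should be removed in turn while the para methoxy group (no chelate possible) and the aryl ester stay intact.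

Step 4
Reactants: 7 3-(2,6-dihydroxy-4-methoxybenzoyl)phenyl pivalate; 8 allyl bromide
Product: 10 3-[2,6-bis(allyloxy)-4-methoxybenzoyl]phenyl pivalate, via mono-allyl ether 9 (not isolated)
Conditions: allyl bromide (3 equiv), K2CO3 (4 equiv), DMF, 60 °C
Reagents that add atoms: allyl bromide, C=CCBr
Why: Williamson etherification, in which carbonate in a dipolar aprotic solvent generates the phenoxides for O-alkylation by the reactive allylic bromide (the second, hydrogen-bonded phenol needs the excess reagent and warming), and the anhydrous medium spares the pivalate.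

Step 5
Reactants: 10 3-[2,6-bis(allyloxy)-4-methoxybenzoyl]phenyl pivalate
Product: 12 3-(3,5-diallyl-2,6-dihydroxy-4-methoxybenzoyl)phenyl pivalate, via mono-Claisen phenol 11 (not isolated)
Conditions: PhNEt2, 195 °C, Ar, sealed tube; 1 M HCl wash
Reagents that add atoms: none
Why: Two successive aromatic Claisen ([3,3]-sigmatropic) rearrangements, in which each allyl ether has one free ortho carbon (C3 or C5) and a shift to the acyl-bearing C1 cannot rearomatise and would only relay to the same C5 or C3 position, so both allyl groups should end where the prenyl groups are needed.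

Step 6
Reactants: 12 3-(3,5-diallyl-2,6-dihydroxy-4-methoxybenzoyl)phenyl pivalate
Product: 13 (3,5-diallyl-2,6-dihydroxy-4-methoxyphenyl)(3-hydroxyphenyl)methanone
Conditions: LiOH·H2O (6 equiv), THF/H2O (degassed), rt → 40 °C; 1 M HCl to pH 3
Reagents that add atoms: none
Why: Saponification of an aryl ester, in which hydroxide attacks the pivaloyl carbonyl and expels the phenoxide, while the doubly ortho-substituted diaryl ketone, the methyl ether and the isolated allyl groups are inert to aqueous base at this temperature.

Step 7
Reactants: 13 (3,5-diallyl-2,6-dihydroxy-4-methoxyphenyl)(3-hydroxyphenyl)methanone; 14 2-methylbut-2-ene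
Product: 16 [2,6-dihydroxy-4-methoxy-3,5-bis(3-methylbut-2-enyl)phenyl](3-hydroxyphenyl)methanone, via mono-prenyl ketone 15 (not isolated)
Conditions: Grubbs II (2 × 5 mol%), 2-methylbut-2-ene/CH2Cl2 (1:1, large excess), 1,4-benzoquinone (10 mol%), 40 °C, sealed tube; then DMSO (Ru scavenger), filtration through neutral SiO2
Reagents that add atoms: 2-methylbut-2-ene, CC=C(C)C
Why: Olefin cross-metathesis by the Chauvin mechanism: the ruthenium alkylidene adds [2+2] to each terminal allyl C=C and cycloreverts to a Ru=CH–CH2Ar carbene, which adds to 2-methylbut-2-ene and cycloreverts to release ArCH2–CH=C(CH3)2 and Ru=CHCH3; this ethylidene carries the chain and takes the former =CH2 terminus away as propene. The closest known reaction type is the allyl-to-prenyl cross-metathesis of ortho-allylphenols with 2-methylbut-2-ene under second-generation Ru–NHC catalysts, which tolerates free phenols and aryl ketones. No ring is closed (joining the C3 and C5 chains would need an impossibly strained meta-bridged seven-membered ring), and no stereocentre or stereogenic alkene arises because each new alkene carbon bears two methyl groups. The selectivity needed is chemoselectivity, for cross- over self-metathesis and for metathesis over ruthenium-hydride-mediated migration of the allyl double bond into conjugation with ring A. The first is secured by the unhindered monosubstituted allyl termini meeting a very large excess of a partner that does not homodimerise productively, so that any homodimer or crotyl intermediate is channelled on to the prenyl product. The second is secured by the benzoquinone additive, which intercepts ruthenium hydrides, and by the mild temperature; the work-up stays acid-free so that the ortho-prenylphenols do not cyclise.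

Compound list
1 | 3-hydroxybenzoic acid | O=C(O)c1cccc(O)c1 | starting material
2 | 3-(pivaloyloxy)benzoic acid | CC(C)(C)C(=O)Oc1cccc(c1)C(=O)O | intermediate
3 | 1,3,5-trimethoxybenzene | COc1cc(OC)cc(OC)c1 | starting material
4 | 3-(chlorocarbonyl)phenyl pivalate | CC(C)(C)C(=O)Oc1cccc(c1)C(Cl)=O | intermediate (not isolated)
5 | 3-(2,4,6-trimethoxybenzoyl)phenyl pivalate | COc1cc(OC)c(C(=O)c2cccc(OC(=O)C(C)(C)C)c2)c(OC)c1 | intermediate
6 | 3-(2-hydroxy-4,6-dimethoxybenzoyl)phenyl pivalate (present in the flask as its boron chelate) | COc1cc(O)c(C(=O)c2cccc(OC(=O)C(C)(C)C)c2)c(OC)c1 | intermediate (not isolated)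
7 | 3-(2,6-dihydroxy-4-methoxybenzoyl)phenyl pivalate | COc1cc(O)c(C(=O)c2cccc(OC(=O)C(C)(C)C)c2)c(O)c1 | intermediate
8 | allyl bromide | C=CCBr | starting material
9 | 3-[2-(allyloxy)-6-hydroxy-4-methoxybenzoyl]phenyl pivalate | COc1cc(O)c(C(=O)c2cccc(OC(=O)C(C)(C)C)c2)c(OCC=C)c1 | intermediate (not isolated)
10 | 3-[2,6-bis(allyloxy)-4-methoxybenzoyl]phenyl pivalate | COc1cc(OCC=C)c(C(=O)c2cccc(OC(=O)C(C)(C)C)c2)c(OCC=C)c1 | intermediate
11 | 3-[3-allyl-6-(allyloxy)-2-hydroxy-4-methoxybenzoyl]phenyl pivalate | COc1cc(OCC=C)c(C(=O)c2cccc(OC(=O)C(C)(C)C)c2)c(O)c1CC=C | intermediate (not isolated)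
12 | 3-(3,5-diallyl-2,6-dihydroxy-4-methoxybenzoyl)phenyl pivalate | COc1c(CC=C)c(O)c(C(=O)c2cccc(OC(=O)C(C)(C)C)c2)c(O)c1CC=C | intermediate
13 | (3,5-diallyl-2,6-dihydroxy-4-methoxyphenyl)(3-hydroxyphenyl)methanone | COc1c(CC=C)c(O)c(C(=O)c2cccc(O)c2)c(O)c1CC=C | intermediate (key-step precursor)
14 | 2-methylbut-2-ene | CC=C(C)C | starting material
15 | [3-allyl-2,6-dihydroxy-4-methoxy-5-(3-methylbut-2-enyl)phenyl](3-hydroxyphenyl)methanone | COc1c(CC=C)c(O)c(C(=O)c2cccc(O)c2)c(O)c1CC=C(C)C | intermediate (not isolated)
16 | [2,6-dihydroxy-4-methoxy-3,5-bis(3-methylbut-2-enyl)phenyl](3-hydroxyphenyl)methanone | COc1c(CC=C(C)C)c(O)c(C(=O)c2cccc(O)c2)c(O)c1CC=C(C)C | target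

Total step count: 7
Longest linear sequence: 7 steps (1 → 2 → 5 → 7 → 10 → 12 → 13 → 16)

Steps most likely to fail

Step 3 (double ortho-demethylation). The cleavage may stall after the first methyl group once the ketone is tied up in the first boron chelate. Forcing it may instead cause loss of the para methyl ether or of the ester. Fallback: set out from 2 and make acid chloride 4 as in step 2. Use it for Friedel–Crafts aroylation of commercial phloroglucinol (Oc1cc(O)cc(O)c1; AlCl3, CH2Cl2/PhNO2, 0 °C → rt), which should give 3-(2,4,6-trihydroxybenzoyl)phenyl pivalate F1. Mono-O-methylation with dimethyl sulfate (1.0 equiv, K2CO3, acetone, rt) should take place at the 4-hydroxyl, the only one not hydrogen-bonded to the ketone. This comes back to the route at 7 without any demethylation.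

Step 5 (double Claisen rearrangement). The second sigmatropic shift may remain incomplete, the freed ortho-allylphenols may cyclise thermally onto their alkenes, or allyl groups may be lost at 195 °C. Fallback: set out from 7 and iodinate both free ring-A positions with N-iodosuccinimide (2.1 equiv, MeCN, 0 °C → rt) to give 3-(2,6-dihydroxy-3,5-diiodo-4-methoxybenzoyl)phenyl pivalate F2. A double Migita–Kosugi–Stille coupling with allyltributylstannane (Pd(PPh3)4, DMF, 80 °C) should then place both allyl groups by cross-coupling in place of rearrangement. This comes back to the route at 12.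

Step 7 (double cross-metathesis). The allyl double bonds may migrate into conjugation with ring A and then be shortened by metathesis, the exchange may stop at the mono-prenyl stage 15, the polar triphenol may deactivate the catalyst, or the ortho-prenylphenols may cyclise to chromans on acidic silica. Fallback: set out from 7 and C-prenylate the phenoxide directly at C3 and C5 with 1-bromo-3-methylbut-2-ene (2.2 equiv, DBU, THF, 0 °C → rt). This is a known but unselective reaction of acylphloroglucinols; it should give 3-[2,6-dihydroxy-4-methoxy-3,5-bis(3-methylbut-2-enyl)benzoyl]phenyl pivalate F3. Ester cleavage with LiOH as in step 6 comes back to the route at the target 16.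

Further compounds
F1 | step 3 | 3-(2,4,6-trihydroxybenzoyl)phenyl pivalate | Oc1cc(O)c(C(=O)c2cccc(OC(=O)C(C)(C)C)c2)c(O)c1
F2 | step 5 | 3-(2,6-dihydroxy-3,5-diiodo-4-methoxybenzoyl)phenyl pivalate | COc1c(I)c(O)c(C(=O)c2cccc(OC(=O)C(C)(C)C)c2)c(O)c1I
F3 | step 7 | 3-[2,6-dihydroxy-4-methoxy-3,5-bis(3-methylbut-2-enyl)benzoyl]phenyl pivalate | COc1c(CC=C(C)C)c(O)c(C(=O)c2cccc(OC(=O)C(C)(C)C)c2)c(O)c1CC=C(C)C
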